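**Strategy.** The achiral target is cut at C3 of the benzofuran, which carries three separable pieces: ring A through C3a, the formyl carbon, and C2 with its aryl group. Because ring A is a threefold-symmetric phloroglucinol, one telescoped operation can join phloroglucinol, nitromethane and a 2-methoxy-4-silyloxyphenylglyoxal. Henry addition and dehydration make the C3–CH2NO2 bond, C-alkylation makes C3–C3a, and cyclodehydration makes O1–C2, closing the furan ring with a nitromethyl group as latent CHO. The formyl group then distinguishes the hydrogen-bonded 4-OH from the 6-OH, and a Claisen shift of a 4-O-(1,1-dimethylallyl) ether places the prenyl group at C5.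

Key step: step 3

Remark: Ebenfuran IV has no stereocentre, so no step needs stereocontrol; 1-(4-hydroxy-2-methoxyphenyl)ethan-1-one and 3-chloro-3-methylbut-1-yne are taken as catalogue compounds, and glyoxal 3 is handled as its hydrate and dried azeotropically before step 3.

**Step 1**
Reactants: 1 1-(4-hydroxy-2-methoxyphenyl)ethan-1-one
Product: 2 1-[2-methoxy-4-(triisopropylsilyloxy)phenyl]ethan-1-one
Conditions: TIPSCl, imidazole, DMF, rt
Reagents that add atoms: triisopropylsilyl chloride, CC(C)[Si](Cl)(C(C)C)C(C)C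
Why: Imidazole-mediated silylation of the only free phenol gives a bulky aryl silyl ether that should survive the acidic and weakly basic steps ahead and fall to fluoride at the end.

**Step 2**
Reactants: 2 1-[2-methoxy-4-(triisopropylsilyloxy)phenyl]ethan-1-one
Product: 3 2-[2-methoxy-4-(triisopropylsilyloxy)phenyl]-2-oxoacetaldehyde
Conditions: SeO2, 1,4-dioxane/H2O (30:1), 95 °C; hydrate dried by toluene azeotrope
Reagents that add atoms: selenium dioxide, O=[Se]=O
Why: Riley oxidation converts the enolisable methyl of an aryl methyl ketone into the aldehyde of an arylglyoxal, and the substrate has no other oxidisable C–H.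

**Step 3**
Reactants: 3 2-[2-methoxy-4-(triisopropylsilyloxy)phenyl]-2-oxoacetaldehyde; 4 nitromethane; 5 phloroglucinol
Product: 9 2-[2-methoxy-4-(triisopropylsilyloxy)phenyl]-3-(nitromethyl)benzofuran-4,6-diol, via nitroaldol 6 (not isolated), via nitroenone 7 (not isolated), via Friedel–Crafts adduct 8 (not isolated)
Conditions: MeNO2 (2 equiv), Et3N (cat.), THF, 0 °C; evaporate; MsCl, Et3N, CH2Cl2, −30 °C; then TFA, phloroglucinol (4 equiv), MeCN, 0 → 40 °C (one flask)
Reagents that add atoms: none
Why: Amine-catalysed Henry addition of nitromethane to the formyl carbon of 3 gives nitroaldol 6, mesylation and E1cB elimination give the (E)-β-nitroenone 7, and after acidification phloroglucinol adds through carbon to the enone carbon β to nitro (α to the ketone) to give 8, whose flanking phenol attacks the protonated aryl ketone and loses water to give the aromatic furan. The closest known reaction types are the telescoped condensations of arylglyoxals, C–H acids and phenols to 2-arylbenzofuran-3-ylmethyl derivatives and the Friedel–Crafts alkylation/cyclodehydration of phenols with β-nitroenones, and each stage (Henry, nitroaldol dehydration, nitroalkene Friedel–Crafts, ketone–phenol cyclodehydration) is standard. The furan ring closes by 5-exo-trig attack of oxygen on the ketone carbonyl (O1–C2) followed by dehydration, driven by aromatisation. No stereocentre is retained, because the racemic carbinol carbon of 6 and the racemic C3 of 8 both become sp2. The step needs C–C bond formation at the carbon next to the ketone, which the nitro group secures as the stronger acceptor, and single alkylation, which the excess of phloroglucinol secures, while the threefold symmetry of phloroglucinol makes every ring carbon and either neighbouring hydroxyl lead to the same benzofuran. Forming 7 before the phenol is added avoids direct hydroxyalkylation by the glyoxal, and the acidic medium disfavours loss of nitrous acid from 8.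

**Step 4**
Reactants: 9 2-[2-methoxy-4-(triisopropylsilyloxy)phenyl]-3-(nitromethyl)benzofuran-4,6-diol
Product: 10 4,6-dihydroxy-2-[2-methoxy-4-(triisopropylsilyloxy)phenyl]benzofuran-3-carbaldehyde
Conditions: aq. TiCl3 (5 equiv), NH4OAc (pH 5–6), THF/H2O, 0 °C → rt
Reagents that add atoms: water, O
Why: In this McMurry reductive Nef reaction Ti(III) reduces the primary nitro group through the oxime to the N–H imine, which hydrolyses in the buffer to the aldehyde, and the non-oxidising, non-basic medium should spare the electron-rich diol ring and the aryl silyl ether.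

**Step 5**
Reactants: 10 4,6-dihydroxy-2-[2-methoxy-4-(triisopropylsilyloxy)phenyl]benzofuran-3-carbaldehyde
Product: 11 4-hydroxy-6-methoxy-2-[2-methoxy-4-(triisopropylsilyloxy)phenyl]benzofuran-3-carbaldehyde
Conditions: MeI (1.1 equiv), K2CO3 (1.1 equiv), dry acetone, rt
Reagents that add atoms: iodomethane, CI
Why: In this chelation-controlled Williamson methylation the 4-OH is hydrogen-bonded to the 3-formyl oxygen and so is less acidic and less nucleophilic, which should leave only the free 6-OH to react with one equivalent of base and MeI, as with 2,4-dihydroxyaryl carbonyl compounds.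

**Step 6**
Reactants: 11 4-hydroxy-6-methoxy-2-[2-methoxy-4-(triisopropylsilyloxy)phenyl]benzofuran-3-carbaldehyde; 12 3-chloro-3-methylbut-1-yne
Product: 13 6-methoxy-2-[2-methoxy-4-(triisopropylsilyloxy)phenyl]-4-[(2-methylbut-3-yn-2-yl)oxy]benzofuran-3-carbaldehyde
Conditions: 12 (3 equiv), DBU, CuCl2·2H2O (cat.), MeCN, 0 °C → rt
Reagents that add atoms: none
Why: In this copper-catalysed propargylic etherification of a phenol with a tertiary propargyl chloride, DBU breaks the hydrogen bond by forming the phenoxide, which should capture the copper-bound propargyl electrophile at the tertiary carbon, a reaction that tolerates ortho-carbonyl phenols.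

**Step 7**
Reactants: 13 6-methoxy-2-[2-methoxy-4-(triisopropylsilyloxy)phenyl]-4-[(2-methylbut-3-yn-2-yl)oxy]benzofuran-3-carbaldehyde
Product: 14 6-methoxy-2-[2-methoxy-4-(triisopropylsilyloxy)phenyl]-4-[(2-methylbut-3-en-2-yl)oxy]benzofuran-3-carbaldehyde
Conditions: H2 (1 atm), Lindlar catalyst, quinoline, EtOAc, rt
Reagents that add atoms: none
Why: Lindlar semihydrogenation of the terminal alkyne should stop at the terminal alkene on the poisoned catalyst and leave the aldehyde, the furan and the silyl ether untouched.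

**Step 8**
Reactants: 14 6-methoxy-2-[2-methoxy-4-(triisopropylsilyloxy)phenyl]-4-[(2-methylbut-3-en-2-yl)oxy]benzofuran-3-carbaldehyde
Product: 16 4-hydroxy-6-methoxy-2-[2-methoxy-4-(triisopropylsilyloxy)phenyl]-5-(3-methylbut-2-en-1-yl)benzofuran-3-carbaldehyde, via ortho-dienone 15 (not isolated)
Conditions: xylenes, 130 °C, sealed tube
Reagents that add atoms: none
Why: The aromatic Claisen rearrangement should deliver the 1,1-dimethylallyl group with allylic transposition as a prenyl group to C5, the only free ortho carbon (the other is the ring-fusion carbon C3a), after which dienone 15 tautomerises to the phenol.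

**Step 9**
Reactants: 16 4-hydroxy-6-methoxy-2-[2-methoxy-4-(triisopropylsilyloxy)phenyl]-5-(3-methylbut-2-en-1-yl)benzofuran-3-carbaldehyde
Product: 17 Ebenfuran IV, 4-hydroxy-2-(4-hydroxy-2-methoxyphenyl)-6-methoxy-5-(3-methylbut-2-en-1-yl)benzofuran-3-carbaldehyde
Conditions: TBAF, AcOH, THF, 0 °C
Reagents that add atoms: none
Why: Fluoride-induced cleavage of the aryl silyl ether, buffered with acetic acid, should free the 4'-OH without affecting the prenyl group, the aldehyde or the methyl ethers.

**Compound list**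
1 | 1-(4-hydroxy-2-methoxyphenyl)ethan-1-one | CC(=O)c1ccc(O)cc1OC | starting material
2 | 1-[2-methoxy-4-(triisopropylsilyloxy)phenyl]ethan-1-one | CC(=O)c1ccc(O[Si](C(C)C)(C(C)C)C(C)C)cc1OC | intermediate
3 | 2-[2-methoxy-4-(triisopropylsilyloxy)phenyl]-2-oxoacetaldehyde | O=CC(=O)c1ccc(O[Si](C(C)C)(C(C)C)C(C)C)cc1OC | intermediate
4 | nitromethane | C[N+](=O)[O-] | starting material
5 | phloroglucinol (benzene-1,3,5-triol) | Oc1cc(O)cc(O)c1 | starting material
6 | 2-hydroxy-1-[2-methoxy-4-(triisopropylsilyloxy)phenyl]-3-nitropropan-1-one (racemic) | O=C(C(O)C[N+](=O)[O-])c1ccc(O[Si](C(C)C)(C(C)C)C(C)C)cc1OC | intermediate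
7 | (E)-1-[2-methoxy-4-(triisopropylsilyloxy)phenyl]-3-nitroprop-2-en-1-one | O=C(/C=C/[N+](=O)[O-])c1ccc(O[Si](C(C)C)(C(C)C)C(C)C)cc1OC | intermediate
8 | 1-[2-methoxy-4-(triisopropylsilyloxy)phenyl]-3-nitro-2-(2,4,6-trihydroxyphenyl)propan-1-one (racemic) | O=C(C(C[N+](=O)[O-])c1c(O)cc(O)cc1O)c1ccc(O[Si](C(C)C)(C(C)C)C(C)C)cc1OC | intermediate
9 | 2-[2-methoxy-4-(triisopropylsilyloxy)phenyl]-3-(nitromethyl)benzofuran-4,6-diol | [O-][N+](=O)Cc1c(-c2ccc(O[Si](C(C)C)(C(C)C)C(C)C)cc2OC)oc2cc(O)cc(O)c12 | intermediate
10 | 4,6-dihydroxy-2-[2-methoxy-4-(triisopropylsilyloxy)phenyl]benzofuran-3-carbaldehyde | O=Cc1c(-c2ccc(O[Si](C(C)C)(C(C)C)C(C)C)cc2OC)oc2cc(O)cc(O)c12 | intermediate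
11 | 4-hydroxy-6-methoxy-2-[2-methoxy-4-(triisopropylsilyloxy)phenyl]benzofuran-3-carbaldehyde | O=Cc1c(-c2ccc(O[Si](C(C)C)(C(C)C)C(C)C)cc2OC)oc2cc(OC)cc(O)c12 | intermediate
12 | 3-chloro-3-methylbut-1-yne | CC(C)(Cl)C#C | starting material
13 | 6-methoxy-2-[2-methoxy-4-(triisopropylsilyloxy)phenyl]-4-[(2-methylbut-3-yn-2-yl)oxy]benzofuran-3-carbaldehyde | O=Cc1c(-c2ccc(O[Si](C(C)C)(C(C)C)C(C)C)cc2OC)oc2cc(OC)cc(OC(C)(C)C#C)c12 | intermediate
14 | 6-methoxy-2-[2-methoxy-4-(triisopropylsilyloxy)phenyl]-4-[(2-methylbut-3-en-2-yl)oxy]benzofuran-3-carbaldehyde | O=Cc1c(-c2ccc(O[Si](C(C)C)(C(C)C)C(C)C)cc2OC)oc2cc(OC)cc(OC(C)(C)C=C)c12 | intermediate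
15 | 6-methoxy-2-[2-methoxy-4-(triisopropylsilyloxy)phenyl]-5-(3-methylbut-2-en-1-yl)-4-oxo-4,5-dihydrobenzofuran-3-carbaldehyde (racemic at C5) | O=Cc1c(-c2ccc(O[Si](C(C)C)(C(C)C)C(C)C)cc2OC)oc2C=C(OC)C(CC=C(C)C)C(=O)c12 | intermediate
16 | 4-hydroxy-6-methoxy-2-[2-methoxy-4-(triisopropylsilyloxy)phenyl]-5-(3-methylbut-2-en-1-yl)benzofuran-3-carbaldehyde | O=Cc1c(-c2ccc(O[Si](C(C)C)(C(C)C)C(C)C)cc2OC)oc2cc(OC)c(CC=C(C)C)c(O)c12 | intermediate
17 | Ebenfuran IV, 4-hydroxy-2-(4-hydroxy-2-methoxyphenyl)-6-methoxy-5-(3-methylbut-2-en-1-yl)benzofuran-3-carbaldehyde | COc1cc(O)ccc1-c1oc2cc(OC)c(CC=C(C)C)c(O)c2c1C=O | target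

**Totals.** Total step count: 9. Longest linear sequence: 9 steps (1 → 17).

**Steps most likely to fail**

Step 3. The nitroenone may oligomerise under the amine base, be captured a second time by the highly nucleophilic ring, or its adduct may shed nitrous acid before the furan closes. The fallback builds the C3 unit by the oxidative 1,2-aryl shift of a chalcone, known chemistry for 3-formyl-2-arylbenzofurans; it sets out from 2 and returns at 10, bypassing steps 3 and 4. The lithium enolate of 2 (LiHMDS, THF, −78 °C) would be added to 2,4,6-tris(methoxymethoxy)benzaldehyde F1 (from commercial 2,4,6-trihydroxybenzaldehyde with MOMCl, NaH, DMF) to give the aldol 3-hydroxy-1-[2-methoxy-4-(triisopropylsilyloxy)phenyl]-3-[2,4,6-tris(methoxymethoxy)phenyl]propan-1-one F2. MsCl/Et3N would dehydrate it to (E)-1-[2-methoxy-4-(triisopropylsilyloxy)phenyl]-3-[2,4,6-tris(methoxymethoxy)phenyl]prop-2-en-1-one F3. PhI(OH)OTs in MeOH/HC(OMe)3 would move the electron-rich aryl ring from Cβ to Cα to give 3,3-dimethoxy-1-[2-methoxy-4-(triisopropylsilyloxy)phenyl]-2-[2,4,6-tris(methoxymethoxy)phenyl]propan-1-one F4. p-TsOH in wet (CF3)2CHOH would then remove the MOM groups, close the furan onto the ketone and unmask the aldehyde to give 10.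

Step 4. The reduction may stall at the oxime or run on to the amine, and the freshly formed aldehyde may condense with the electron-rich ring. The fallback sets out from 9 and returns at 10 in two deliberate stages: SnCl2·2H2O, PhSH and Et3N would reduce the nitro group only as far as (E)-4,6-dihydroxy-2-[2-methoxy-4-(triisopropylsilyloxy)phenyl]benzofuran-3-carbaldehyde oxime F5, and transoximation with aqueous glyoxylic acid in THF would release 10.

Step 6. O-Alkylation of the hydrogen-bonded, peri-crowded 4-OH may be slow, so that the tertiary propargyl electrophile is lost by elimination. The fallback sets out from 11 and returns at 14, bypassing steps 6 and 7: Pd(PPh3)4-catalysed decarboxylative allylation with tert-butyl 2-methylbut-3-en-2-yl carbonate (CC(C)(C)OC(=O)OC(C)(C)C=C) in THF at 0 °C would give the branched 1,1-dimethylallyl ether 14 directly.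

**Further compounds**
F1 | step 3 | 2,4,6-tris(methoxymethoxy)benzaldehyde | COCOc1cc(OCOC)c(C=O)c(OCOC)c1
F2 | step 3 | 3-hydroxy-1-[2-methoxy-4-(triisopropylsilyloxy)phenyl]-3-[2,4,6-tris(methoxymethoxy)phenyl]propan-1-one (racemic) | COCOc1cc(OCOC)c(C(O)CC(=O)c2ccc(O[Si](C(C)C)(C(C)C)C(C)C)cc2OC)c(OCOC)c1
F3 | step 3 | (E)-1-[2-methoxy-4-(triisopropylsilyloxy)phenyl]-3-[2,4,6-tris(methoxymethoxy)phenyl]prop-2-en-1-one | COCOc1cc(OCOC)c(/C=C/C(=O)c2ccc(O[Si](C(C)C)(C(C)C)C(C)C)cc2OC)c(OCOC)c1
F4 | step 3 | 3,3-dimethoxy-1-[2-methoxy-4-(triisopropylsilyloxy)phenyl]-2-[2,4,6-tris(methoxymethoxy)phenyl]propan-1-one (racemic) | COCOc1cc(OCOC)c(C(C(OC)OC)C(=O)c2ccc(O[Si](C(C)C)(C(C)C)C(C)C)cc2OC)c(OCOC)c1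
F5 | step 4 | (E)-4,6-dihydroxy-2-[2-methoxy-4-(triisopropylsilyloxy)phenyl]benzofuran-3-carbaldehyde oxime | O/N=C/c1c(-c2ccc(O[Si](C(C)C)(C(C)C)C(C)C)cc2OC)oc2cc(O)cc(O)c12
F0 | step 6 | none | none
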